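All runs stem from a simulated flask with constants of no real substance; noise was put on by code.

Two questions stood over this flask, and I wanted one carried number for the first.

| flask | starting material | gas | free catalyst | second catalyst | remark | time |
|---|---|---|---|---|---|---|
| gamma | 0.11 M | 3.1 mM (held) | 2.7 mM | 2.1 mM | run made earlier |  |
| zeta | 0.18 M | 3.1 mM (held) | 2.7 mM | 2.1 mM | run made earlier |  |
| flask | 0.082 M | 3.1 mM (held) | 2.7 mM | 2.1 mM |  | 20 min |

| run | time / min | target / % | starting material / % |
|---|---|---|---|
| gamma | 2.50 | 32.4 | 11.5 |
| gamma | 8.00 | 43.6 | 0.8 |
| gamma | 12.0 | 45.1 | 0 |
| gamma | 20.0 | 47.7 | 0.1 |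
| zeta | 2.50 | 23.3 | 6.4 |
| zeta | 8.00 | 33.8 | 0 |
| zeta | 12.0 | 36.5 | 0 |
| zeta | 20.0 | 33.2 | 0.7 |

(each reading ± 1 percentage point)

- target at 20 min, in percent of the starting material charged
- concentration of coupling partner in solution at 20 min, in percent of saturation

Dividing the rate of the coupling step by that of the side step cancels [intermediate] and drops time, leaving target per side product, a selectivity factor, proportional to [coupling partner][second catalyst]/[starting material]. So, with the gas and both catalysts as in these runs, I took the final ratio of target to side product as inversely proportional to the charge. Its constant is the even-split charge, the charge at which the two hold equal shares.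

Averaging the readings at 12.0 min and 20.0 min gave target 46.4% in gamma and 34.9% in zeta. Counting the rest as side product, these gave 0.0952 M and 0.0963 M, so I carried the even-split charge 0.0958 M.

The share read lower in zeta than in gamma, so for the flask, charged less than gamma, I took gamma's 46.4% as my lower bound. But [target] read higher in zeta than in gamma, so I took gamma's [target], spread over the flask's charge, as my upper bound, 62.2%. Inside that bracket, my reckoning gave 53.9%, and I expected [coupling partner] near 3.1 mM.

The forecast gave 56% and 98%, its target above my figure but inside the bracket, on the ground that “Coupling, fed by gas uptake, competes with dimerisation by starting material”.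

The flask gave 55.7% and >99.9%, with side product holding 44.3% and starting material 0%, so the forecast stood, and my figure lay 1.8 percentage points low.

    starting material + free catalyst ⇌ free catalyst + intermediate (K = 0.680, k = 55.0 /M/s)
    coupling partner + second catalyst + intermediate → second catalyst + target (k = 3500 /M²/s)
    gas ⇌ coupling partner, rate k3*(csat - [coupling partner]) (kL = 0.210 /s)
    starting material + intermediate → side product (k = 0.270 /M/s)

A neighbour charged with 0.21 M lies above the even-split charge, and the same reckoning gave it 31.3% target. Its result was 30.9% target, with side product holding 69.1%.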